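Locants follow benzofuran numbering. The styryl-bearing dihydrobenzofuran is unprimed (O1, C2, C3, benzo ring A = C3a to C7a) and the other one is primed (benzo ring B). TBS = tert-butyldimethylsilyl.
Endgame: global desilylation, preceded by a Heck reaction that places the 4-oxystyryl group on C4–Br of ring A.
Key disconnection: the ring O1–C2–C3–C3a–C7a is not closed directly but grows from the cyclopropane C2–C3–C3a of a spiro[2.5]octa-5,7-dien-4-one in which ring A (bought flat as 5-bromoresorcinol) is dearomatised (C7a=O, C3a spiro). The cyclopropane is made by enantioselective carbene transfer from the ring A o-quinone diazide to the stilbene C=C of a protected dimer, and in the same flask it takes in C7a and O1 while ring A rearomatises.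
Enabling feature: C3a lies next to C7a–O1 and para to C6–O, so ring A can exist as a cyclohexadienone with a carbene or spiro centre at C3a. C2 carries a 4-oxygenated phenyl ring, so the cyclopropane bond C3a–C2 is the one that ionises, and the C7a oxygen closes on a quinone-methide-like C2 as in the presumed biosynthesis.
The protected dimer comes from the same tactic one unit earlier (resveratrol silyl ether + symmetric ring B o-quinone diazide, then Heck reaction). Rings form in the order primed cyclopropane, primed dihydrofuran, unprimed cyclopropane, unprimed dihydrofuran.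

Key step: step 13

Assumption: the sense of induction of Rh2(S-TCPTTL)4 (dirhodium tetrakis[N-tetrachlorophthaloyl-(S)-tert-leucinate]) and of its enantiomer Rh2(R-TCPTTL)4 is assigned by analogy with styrene cyclopropanations. If it proves opposite, the two catalysts are exchanged between steps 7 and 13.

Step 1
Reactants: 1 resveratrol
Product: 2 (E)-3,5,4'-tris(TBS-oxy)stilbene
Conditions: TBSCl (3.6 equiv), imidazole, DMF, rt
Reagents that add atoms: tert-butyldimethylsilyl chloride CC(C)(C)[Si](C)(C)Cl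
Why: Imidazole-promoted O-silylation masks all three phenols with groups that keep the alkene electron-rich, tolerate carbene transfer and Heck coupling, and leave with fluoride at the end, and no stereocentre is formed.

Step 2
Reactants: 3 5-bromo-1,3-difluoro-2-nitrobenzene
Product: 4 5-bromo-1,3-dimethoxy-2-nitrobenzene
Conditions: NaOMe (2.1 equiv), MeOH, 0 °C to 50 °C
Reagents that add atoms: sodium methoxide C[O-].[Na+]
Why: In this nucleophilic aromatic substitution (addition–elimination) the two fluorides ortho to the nitro group are displaced much faster than the para bromide, which fixes the O,N,O pattern of ring B without regiochemical ambiguity.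

Step 3
Reactants: 4 5-bromo-1,3-dimethoxy-2-nitrobenzene
Product: 5 5-bromo-2-nitrobenzene-1,3-diol
Conditions: BBr3 (3 equiv), CH2Cl2, −78 °C to rt; then H2O
Reagents that add atoms: none
Why: Lewis-acid ether cleavage with BBr3 removes both methyl groups by bromide attack on the boron-activated ethers, and the nitro group and aryl bromide are inert to it.

Step 4
Reactants: 5 5-bromo-2-nitrobenzene-1,3-diol
Product: 6 2-amino-5-bromobenzene-1,3-diol
Conditions: H2 (1 atm), Pt/C (sulfided), EtOAc, rt
Reagents that add atoms: none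
Why: Catalytic hydrogenation over sulfided platinum reduces the nitroarene to the aniline without hydrogenolysis of the C–Br bond, and the air-sensitive aminoresorcinol is used at once.

Step 5
Reactants: 6 2-amino-5-bromobenzene-1,3-diol
Product: 7 3-bromo-6-diazo-5-hydroxycyclohexa-2,4-dien-1-one
Conditions: t-BuONO (1.2 equiv), MeCN, 0 °C
Reagents that add atoms: tert-butyl nitrite CC(C)(C)ON=O
Why: Diazotisation with an alkyl nitrite gives the o-hydroxy diazonium ion, which loses its acidic phenolic proton and settles as the neutral o-quinone diazide.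

Step 6
Reactants: 7 3-bromo-6-diazo-5-hydroxycyclohexa-2,4-dien-1-one
Product: 8 3-bromo-5-(TBS-oxy)-6-diazocyclohexa-2,4-dien-1-one
Conditions: TBSOTf (1.1 equiv), 2,6-lutidine, CH2Cl2, −78 °C to 0 °C
Reagents that add atoms: tert-butyldimethylsilyl triflate CC(C)(C)[Si](C)(C)OS(=O)(=O)C(F)(F)F
Why: O-silylation removes the acidic OH that would quench the carbene by O–H insertion, and because the two oxygens flanking the diazo carbon are equivalent only one product can form.

Step 7
Reactants: 2 (E)-3,5,4'-tris(TBS-oxy)stilbene, 8 3-bromo-5-(TBS-oxy)-6-diazocyclohexa-2,4-dien-1-one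
Product: 10 (2R,3R)-6-bromo-2,3-diaryl-2,3-dihydrobenzofuran tetrakis-TBS ether, via spirocyclopropane 9 (not isolated)
Conditions: 8 added slowly to 2 (1.5 equiv), Rh2(S-TCPTTL)4 (1 mol%), toluene, 25 °C; then (CF3)2CHOH, 25 °C
Reagents that add atoms: none
Why: Proposed new method: the dirhodium carbene from 8 adds to the E-alkene of 2 in an asynchronous [2+1] addition (first bond at the carbon next to the 3,5-disilyloxyphenyl ring) to give trans-cyclopropane 9, whose bond to the 4-silyloxybenzylic carbon heterolyses so that the ketone oxygen closes 5-exo-trig on that carbon as ring B rearomatises (Cloke–Wilson rearrangement), with C3' set by the face selection of the chiral catalyst and C2' set trans to it in the reversible closure, the closest known type being the dirhodium-catalysed formal [3+2] addition of cyclic 2-diazo-1,3-diketones and naphthoquinone diazides to styrenes.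

Step 8
Reactants: 10 (2R,3R)-6-bromo-2,3-diaryl-2,3-dihydrobenzofuran tetrakis-TBS ether, 11 4-(TBS-oxy)styrene
Product: 12 (2R,3R)-6-[(E)-4-(TBS-oxy)styryl]-2,3-diaryl-2,3-dihydrobenzofuran pentakis-TBS ether
Conditions: Pd2(dba)3 (2.5 mol%), P(t-Bu)3·HBF4 (10 mol%), Cy2NMe, 1,4-dioxane, 80 °C
Reagents that add atoms: none
Why: The Heck reaction at the unhindered C6' bromide proceeds by syn insertion and syn β-hydride elimination to the E-stilbene, and the amine base in an aprotic solvent leaves the aryl silyl ethers and both stereocentres untouched.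

Step 9
Reactants: 13 5-bromobenzene-1,3-diol
Product: 14 5-bromo-4-nitrobenzene-1,3-diol
Conditions: HNO3 (1.0 equiv), AcOH, 10 °C
Reagents that add atoms: nitric acid O[N+](=O)[O-]
Why: Electrophilic aromatic nitration goes to C4, which is ortho to one hydroxyl and para to the other as in resorcinol itself, and any isomer nitrated between the hydroxyls is removed by chromatography.

Step 10
Reactants: 14 5-bromo-4-nitrobenzene-1,3-diol
Product: 15 3-bromo-5-(TBS-oxy)-2-nitrophenol
Conditions: TBSCl (1.0 equiv), imidazole, CH2Cl2, 0 °C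
Reagents that add atoms: tert-butyldimethylsilyl chloride CC(C)(C)[Si](C)(C)Cl
Why: Chemoselective O-silylation takes the hydroxyl para to the nitro group because the ortho hydroxyl is held in an intramolecular hydrogen bond to the nitro oxygen and is also more hindered.

Step 11
Reactants: 15 3-bromo-5-(TBS-oxy)-2-nitrophenol
Product: 16 2-amino-3-bromo-5-(TBS-oxy)phenol
Conditions: H2 (1 atm), Pt/C (sulfided), EtOAc, rt
Reagents that add atoms: none
Why: Catalytic hydrogenation over sulfided platinum reduces the nitro group under neutral conditions that spare the C–Br bond and the aryl silyl ether.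

Step 12
Reactants: 16 2-amino-3-bromo-5-(TBS-oxy)phenol
Product: 17 5-bromo-3-(TBS-oxy)-6-diazocyclohexa-2,4-dien-1-one
Conditions: t-BuONO (1.2 equiv), MeCN, 0 °C; filtration through neutral alumina
Reagents that add atoms: tert-butyl nitrite CC(C)(C)ON=O
Why: Diazotisation of the o-aminophenol with an alkyl nitrite and loss of the phenolic proton gives the neutral o-quinone diazide, in which ring A is already stored in dearomatised form with the future C3a as the diazo carbon.

Step 13
Reactants: 12 (2R,3R)-6-[(E)-4-(TBS-oxy)styryl]-2,3-diaryl-2,3-dihydrobenzofuran pentakis-TBS ether, 17 5-bromo-3-(TBS-oxy)-6-diazocyclohexa-2,4-dien-1-one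
Product: 19 (2S,3S)-4-bromo bis(dihydrobenzofuran) hexakis-TBS ether, via spirocyclopropane 18 (not isolated)
Conditions: 17 (1.5 equiv) added over 3 h to 12, Rh2(R-TCPTTL)4 (2 mol%), toluene, 25 °C; then (CF3)2CHOH, 25 °C
Reagents that add atoms: none
Why: Proposed new method: Rh2(R-TCPTTL)4 expels N2 from 17 and the electrophilic quinoid carbene at C3a adds to the E-alkene of 12 in an asynchronous [2+1] addition (first bond C3a–C3, charge build-up at C2 next to the 4-silyloxyphenyl ring) to give trans-cyclopropane 18; the closest known reactions are dirhodium-catalysed cyclopropanations and formal [3+2] additions of quinone diazides and cyclic 2-diazo-1,3-diketones to styrenes and the Cloke–Wilson rearrangement of spirocyclopropyl ketones, none of them shown for a trans-stilbene with a monocyclic o-quinone diazide under catalyst control. In the ionising co-solvent the donor–acceptor bond C3a–C2 of 18 heterolyses, ring A rearomatises to the C7a phenolate, and this oxygen closes on the quinone-methide-like C2 in a 5-exo-trig mode, so the three-membered ring C2–C3–C3a takes in C7a and O1 and becomes the five-membered ring. C3 is set during carbene transfer by the chiral catalyst pocket, which selects the alkene face (the primed stereocentres are too remote to interfere), and it is untouched afterwards because both of its ring bonds persist. C2 is set in the ring closure by C3, the two aryl groups ending up trans in a closure that is reversible under the conditions, and the spiro centre C3a, formed as either epimer, is erased. The step needs chemoselectivity for the only alkene over the silyloxyarenes (whose free positions are shielded by the silyl groups), cleavage of C3a–C2 rather than C3a–C3 (4-silyloxyphenyl at C2 against an aryl ring with only meta oxygens at C3), and O-closure rather than return to the cyclopropane (secured by the aromatisation of ring A).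

Step 14
Reactants: 19 (2S,3S)-4-bromo bis(dihydrobenzofuran) hexakis-TBS ether, 11 4-(TBS-oxy)styrene
Product: 20 heptakis-TBS ether of the target
Conditions: Pd2(dba)3 (5 mol%), P(t-Bu)3·HBF4 (20 mol%), Cy2NMe, 1,4-dioxane, 100 °C
Reagents that add atoms: none
Why: The Heck reaction with a bulky electron-rich phosphine allows oxidative addition of zerovalent palladium at the hindered C4 bromide, syn insertion and syn β-hydride elimination give the E-alkene, and no stereocentre is touched.

Step 15
Reactants: 20 heptakis-TBS ether of the target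
Product: 21 target CNP0188679.4
Conditions: TBAF (8 equiv), AcOH (8 equiv), THF, 0 °C, argon
Reagents that add atoms: none
Why: Fluoride-induced desilylation buffered with acetic acid frees all seven phenols without strong acid or free phenoxide, so neither dihydrofuran ring opens and the stilbene does not cyclise onto it.

Compound list
1 | resveratrol, (E)-5-(4-hydroxystyryl)benzene-1,3-diol | Oc1ccc(/C=C/c2cc(O)cc(O)c2)cc1 | starting material
2 | (E)-3,5,4'-tris(TBS-oxy)stilbene | CC(C)(C)[Si](C)(C)Oc1ccc(/C=C/c2cc(O[Si](C)(C)C(C)(C)C)cc(O[Si](C)(C)C(C)(C)C)c2)cc1 | intermediate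
3 | 5-bromo-1,3-difluoro-2-nitrobenzene | O=[N+]([O-])c1c(F)cc(Br)cc1F | starting material
4 | 5-bromo-1,3-dimethoxy-2-nitrobenzene | COc1cc(Br)cc(OC)c1[N+](=O)[O-] | intermediate
5 | 5-bromo-2-nitrobenzene-1,3-diol | Oc1cc(Br)cc(O)c1[N+](=O)[O-] | intermediate
6 | 2-amino-5-bromobenzene-1,3-diol | Nc1c(O)cc(Br)cc1O | intermediate
7 | 3-bromo-6-diazo-5-hydroxycyclohexa-2,4-dien-1-one | O=C1C=C(Br)C=C(O)C1=[N+]=[N-] | intermediate
8 | 3-bromo-5-(TBS-oxy)-6-diazocyclohexa-2,4-dien-1-one | O=C1C=C(Br)C=C(O[Si](C)(C)C(C)(C)C)C1=[N+]=[N-] | intermediate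
9 | (1R,2R)-6-bromo-8-(TBS-oxy)-1-[3,5-bis(TBS-oxy)phenyl]-2-[4-(TBS-oxy)phenyl]spiro[2.5]octa-5,7-dien-4-one, trans-diaryl, either configuration at the spiro carbon | O=C1C=C(Br)C=C(O[Si](C)(C)C(C)(C)C)C12[C@@H](c1ccc(O[Si](C)(C)C(C)(C)C)cc1)[C@@H]2c1cc(O[Si](C)(C)C(C)(C)C)cc(O[Si](C)(C)C(C)(C)C)c1 | intermediate
10 | (2R,3R)-6-bromo-4-(TBS-oxy)-3-[3,5-bis(TBS-oxy)phenyl]-2-[4-(TBS-oxy)phenyl]-2,3-dihydrobenzofuran | Brc1cc(O[Si](C)(C)C(C)(C)C)c2c(c1)O[C@@H](c1ccc(O[Si](C)(C)C(C)(C)C)cc1)[C@@H]2c1cc(O[Si](C)(C)C(C)(C)C)cc(O[Si](C)(C)C(C)(C)C)c1 | intermediate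
11 | 4-(TBS-oxy)styrene | C=Cc1ccc(O[Si](C)(C)C(C)(C)C)cc1 | starting material
12 | (2R,3R)-4-(TBS-oxy)-3-[3,5-bis(TBS-oxy)phenyl]-2-[4-(TBS-oxy)phenyl]-6-[(E)-4-(TBS-oxy)styryl]-2,3-dihydrobenzofuran | CC(C)(C)[Si](C)(C)Oc1ccc(/C=C/c2cc(O[Si](C)(C)C(C)(C)C)c3c(c2)O[C@@H](c2ccc(O[Si](C)(C)C(C)(C)C)cc2)[C@@H]3c2cc(O[Si](C)(C)C(C)(C)C)cc(O[Si](C)(C)C(C)(C)C)c2)cc1 | intermediate
13 | 5-bromobenzene-1,3-diol (5-bromoresorcinol) | Oc1cc(O)cc(Br)c1 | starting material
14 | 5-bromo-4-nitrobenzene-1,3-diol | Oc1cc(O)c([N+](=O)[O-])c(Br)c1 | intermediate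
15 | 3-bromo-5-(TBS-oxy)-2-nitrophenol | CC(C)(C)[Si](C)(C)Oc1cc(O)c([N+](=O)[O-])c(Br)c1 | intermediate
16 | 2-amino-3-bromo-5-(TBS-oxy)phenol | CC(C)(C)[Si](C)(C)Oc1cc(O)c(N)c(Br)c1 | intermediate
17 | 5-bromo-3-(TBS-oxy)-6-diazocyclohexa-2,4-dien-1-one | O=C1C=C(O[Si](C)(C)C(C)(C)C)C=C(Br)C1=[N+]=[N-] | intermediate
18 | (1S,2S)-8-bromo-6-(TBS-oxy)-1-{(2R,3R)-4-(TBS-oxy)-3-[3,5-bis(TBS-oxy)phenyl]-2-[4-(TBS-oxy)phenyl]-2,3-dihydrobenzofuran-6-yl}-2-[4-(TBS-oxy)phenyl]spiro[2.5]octa-5,7-dien-4-one, trans-diaryl, either configuration at the spiro carbon | O=C1C=C(O[Si](C)(C)C(C)(C)C)C=C(Br)C12[C@H](c1cc(O[Si](C)(C)C(C)(C)C)c3c(c1)O[C@@H](c1ccc(O[Si](C)(C)C(C)(C)C)cc1)[C@@H]3c1cc(O[Si](C)(C)C(C)(C)C)cc(O[Si](C)(C)C(C)(C)C)c1)[C@H]2c1ccc(O[Si](C)(C)C(C)(C)C)cc1 | intermediate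
19 | (2S,3S)-4-bromo-6-(TBS-oxy)-2-[4-(TBS-oxy)phenyl]-3-{(2R,3R)-4-(TBS-oxy)-3-[3,5-bis(TBS-oxy)phenyl]-2-[4-(TBS-oxy)phenyl]-2,3-dihydrobenzofuran-6-yl}-2,3-dihydrobenzofuran | Brc1cc(O[Si](C)(C)C(C)(C)C)cc2c1[C@H](c1cc(O[Si](C)(C)C(C)(C)C)c3c(c1)O[C@@H](c1ccc(O[Si](C)(C)C(C)(C)C)cc1)[C@@H]3c1cc(O[Si](C)(C)C(C)(C)C)cc(O[Si](C)(C)C(C)(C)C)c1)[C@@H](c1ccc(O[Si](C)(C)C(C)(C)C)cc1)O2 | intermediate
20 | heptakis-TBS ether of the target: as 19 with (E)-4-(TBS-oxy)styryl in place of bromine at C4 | CC(C)(C)[Si](C)(C)Oc1ccc(/C=C/c2cc(O[Si](C)(C)C(C)(C)C)cc3c2[C@H](c2cc(O[Si](C)(C)C(C)(C)C)c4c(c2)O[C@@H](c2ccc(O[Si](C)(C)C(C)(C)C)cc2)[C@@H]4c2cc(O[Si](C)(C)C(C)(C)C)cc(O[Si](C)(C)C(C)(C)C)c2)[C@@H](c2ccc(O[Si](C)(C)C(C)(C)C)cc2)O3)cc1 | intermediate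
21 | 5-[(2R,3R)-4-hydroxy-6-{(2S,3S)-6-hydroxy-2-(4-hydroxyphenyl)-4-[(E)-2-(4-hydroxyphenyl)ethenyl]-2,3-dihydro-1-benzofuran-3-yl}-2-(4-hydroxyphenyl)-2,3-dihydro-1-benzofuran-3-yl]benzene-1,3-diol (CNP0188679.4) | Oc1ccc(/C=C/c2cc(O)cc3c2[C@H](c2cc(O)c4c(c2)O[C@@H](c2ccc(O)cc2)[C@@H]4c2cc(O)cc(O)c2)[C@@H](c2ccc(O)cc2)O3)cc1 | target

Total step count: 15.
Longest linear sequence: 10 steps (3 to 21 through steps 2, 3, 4, 5, 6, 7, 8, 13, 14 and 15).

Steps most likely to fail

**Step 13.**
- Risk: carbene transfer to the hindered trans-1,2-diarylalkene may be slower than carbene dimerisation or azine formation. Face selection by the catalyst on a large substrate may be poor. Loss of the C3 proton from the opened cyclopropane may compete with ring closure.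
- Fallback: it sets out from 10 and 13 and returns at 19, using a known formal [4+1] annulation of an in situ generated o-quinone methide with a sulfur ylide.
- Ring A piece: Vilsmeier–Haack formylation of 13 (POCl3, DMF) gives 2-bromo-4,6-dihydroxybenzaldehyde F1. Its non-chelated hydroxyl is silylated (TBSCl, imidazole) to 2-bromo-6-hydroxy-4-(TBS-oxy)benzaldehyde F2.
- Union: bromine–lithium exchange on 10 (n-BuLi, THF, −78 °C) and addition to the sodium phenolate of F2 gives the o-hydroxybenzhydrol F3.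
- Ylide precursor: purchased 4-(TBS-oxy)benzyl bromide and tetrahydrothiophene give 1-[4-(TBS-oxy)benzyl]tetrahydrothiophenium bromide F4.
- Annulation: with Cs2CO3 in CH2Cl2, F3 loses water and takes up the ylide of F4 by conjugate addition at C3 and 5-exo-tet O-alkylation at C2, giving the trans-dihydrobenzofuran. Compound 19 is then separated by chromatography from the (2R,3R)-configured diastereomer F5.

**Step 7.**
- Risk: enantiofacial discrimination of an acyclic trans-stilbene may be poor, and carbene dimerisation may outrun addition.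
- Fallback: it sets out from 13 and returns at 10, using the same known annulation followed by resolution.
- Aryl piece: compound 13 is silylated twice to 1-bromo-3,5-bis(TBS-oxy)benzene F6.
- Ring B piece: purchased 4-bromo-2,6-dimethoxybenzaldehyde is demethylated with BBr3 to 4-bromo-2,6-dihydroxybenzaldehyde F7 and monosilylated to 4-bromo-2-hydroxy-6-(TBS-oxy)benzaldehyde F8.
- Union: bromine–lithium exchange on F6 and addition to the sodium phenolate of F8 gives the o-hydroxybenzhydrol F9.
- Annulation and resolution: Cs2CO3 with the sulfonium salt F4 converts F9 into the racemic trans-dihydrobenzofuran. Preparative chromatography on a chiral stationary phase then gives 10 and removes the enantiomer F10.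

**Step 14.**
- Risk: oxidative addition and alkene insertion at the C4 bromide, which is flanked by the C3 substituent, may be slow. Protodebromination or thermal loss of silyl groups could then take over.
- Fallback: it sets out from 19 and returns at 20, forming the C=C bond by olefination instead of cross-coupling.
- Aldehyde: bromine–lithium exchange on 19 (n-BuLi, THF, −78 °C) and quenching with DMF gives the C4 carbaldehyde F11.
- Phosphonate: purchased 4-(TBS-oxy)benzyl bromide and P(OEt)3 give diethyl [4-(TBS-oxy)benzyl]phosphonate F12 by a Michaelis–Arbuzov reaction.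
- Olefination: a Horner–Wadsworth–Emmons reaction of F11 with F12 (NaH, THF, 0 °C) gives the E-stilbene 20.

Further compounds
F1 | step 13 | 2-bromo-4,6-dihydroxybenzaldehyde | O=Cc1c(O)cc(O)cc1Br
F2 | step 13 | 2-bromo-6-hydroxy-4-(TBS-oxy)benzaldehyde | O=Cc1c(O)cc(O[Si](C)(C)C(C)(C)C)cc1Br
F3 | step 13 | 3-bromo-2-{hydroxy[(2R,3R)-4-(TBS-oxy)-3-[3,5-bis(TBS-oxy)phenyl]-2-[4-(TBS-oxy)phenyl]-2,3-dihydrobenzofuran-6-yl]methyl}-5-(TBS-oxy)phenol, both carbinol epimers | OC(c1c(O)cc(O[Si](C)(C)C(C)(C)C)cc1Br)c1cc(O[Si](C)(C)C(C)(C)C)c2c(c1)O[C@@H](c1ccc(O[Si](C)(C)C(C)(C)C)cc1)[C@@H]2c1cc(O[Si](C)(C)C(C)(C)C)cc(O[Si](C)(C)C(C)(C)C)c1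
F4 | step 13 | 1-[4-(TBS-oxy)benzyl]tetrahydrothiophenium bromide | CC(C)(C)[Si](C)(C)Oc1ccc(C[S+]2CCCC2)cc1.[Br-]
F5 | step 13 | diastereomer of 19 with (2R,3R) configuration in the unprimed ring | Brc1cc(O[Si](C)(C)C(C)(C)C)cc2c1[C@@H](c1cc(O[Si](C)(C)C(C)(C)C)c3c(c1)O[C@@H](c1ccc(O[Si](C)(C)C(C)(C)C)cc1)[C@@H]3c1cc(O[Si](C)(C)C(C)(C)C)cc(O[Si](C)(C)C(C)(C)C)c1)[C@H](c1ccc(O[Si](C)(C)C(C)(C)C)cc1)O2
F6 | step 7 | 1-bromo-3,5-bis(TBS-oxy)benzene | Brc1cc(O[Si](C)(C)C(C)(C)C)cc(O[Si](C)(C)C(C)(C)C)c1
F7 | step 7 | 4-bromo-2,6-dihydroxybenzaldehyde | O=Cc1c(O)cc(Br)cc1O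
F8 | step 7 | 4-bromo-2-hydroxy-6-(TBS-oxy)benzaldehyde | O=Cc1c(O)cc(Br)cc1O[Si](C)(C)C(C)(C)C
F9 | step 7 | 5-bromo-2-{[3,5-bis(TBS-oxy)phenyl](hydroxy)methyl}-3-(TBS-oxy)phenol, racemic | OC(c1c(O)cc(Br)cc1O[Si](C)(C)C(C)(C)C)c1cc(O[Si](C)(C)C(C)(C)C)cc(O[Si](C)(C)C(C)(C)C)c1
F10 | step 7 | (2S,3S) enantiomer of 10 | Brc1cc(O[Si](C)(C)C(C)(C)C)c2c(c1)O[C@H](c1ccc(O[Si](C)(C)C(C)(C)C)cc1)[C@H]2c1cc(O[Si](C)(C)C(C)(C)C)cc(O[Si](C)(C)C(C)(C)C)c1
F11 | step 14 | C4 carbaldehyde corresponding to 19 (CHO in place of Br) | O=Cc1cc(O[Si](C)(C)C(C)(C)C)cc2c1[C@H](c1cc(O[Si](C)(C)C(C)(C)C)c3c(c1)O[C@@H](c1ccc(O[Si](C)(C)C(C)(C)C)cc1)[C@@H]3c1cc(O[Si](C)(C)C(C)(C)C)cc(O[Si](C)(C)C(C)(C)C)c1)[C@@H](c1ccc(O[Si](C)(C)C(C)(C)C)cc1)O2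
F12 | step 14 | diethyl [4-(TBS-oxy)benzyl]phosphonate | CCOP(=O)(Cc1ccc(O[Si](C)(C)C(C)(C)C)cc1)OCC
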